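Slowness was my worry in Sunday's flask, the coldest of these at 20 °C, so this bench note is mainly about that flask.

all flasks: substrate 1.0 M; reagent 1.50 M; free catalyst 48 mM; time 20 h

|  | temperature |
|---|---|
| Monday's | 45 °C |
| Saturday's | 95 °C |
| Tuesday's | 70 °C |
| Sunday's | 20 °C |

    reagent + free catalyst → catalyst intermediate A (k1 = 1.4 × 10⁻⁴ /M/s, Ea1 = 77.0 kJ/mol)
    substrate + catalyst intermediate A ⇌ catalyst intermediate B (K2 = 9.4 /M, k2 = 3.9 × 10⁻⁴ /M/s, Ea2 = 65.0 kJ/mol, ΔH2 = −49.0 kJ/mol)
    catalyst intermediate B → free catalyst + target (k3 = 3.2 × 10⁻⁴ /s, Ea3 = 79.0 kJ/mol)
    2 substrate → self-condensation product (k4 = 1.9 × 10⁻⁵ /M/s, Ea4 = 68.0 kJ/mol)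
    substrate + target → side product (k5 = 5.5 × 10⁻⁷ /M/s, Ea5 = 70.0 kJ/mol)
    (constants at 20 °C)

- in percentages every species weighs as the substrate in it: one self-condensation product or side product counts as two
- where a step has two of a species, its rate is k times that concentration squared, and two are used at each turn
- the list of constants is for 20 °C, to be carried to other temperatures by the activation energies and enthalpies

- which flask leads in amount of target, in percent of the substrate charged ("all alike" within 1.5 percentage points) (Monday's / Saturday's / Tuesday's / Sunday's / all alike)
- how much target is there at the end, in percent of the substrate charged: Monday's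
- how much target is there at the end, in percent of the substrate charged: Saturday's
- how much target is there at the end, in percent of the substrate charged: Tuesday's
- how much target is there at the end, in percent of the substrate charged: Sunday's

At the start, Sunday's flask held substrate, reagent and free catalyst, and two routes competed for the substrate. One turn of the catalyst meant three waits: 1.32 h for reagent, 0.868 h for the release of target, and 0.805 h for substrate. That last wait was reckoned at the charged c(substrate), lengthened for catalyst intermediate B falling back, and it grows as c(substrate) falls. So the catalyst could use at most 16.0 mM/h, while self-condensation began at 137 mM/h, which is faster.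

I therefore treated the target as a small correction to the self-condensation. Taking that step alone, its first half-life was 7.31 h, and c(substrate) would stand near 0.268 M at 20 h. Along that falling curve I summed the number of turns one catalyst completes in the run, the turns per catalyst: 5.01. That meant 24.0 % target in Sunday's flask. I took this as high, since the curve ignored the catalyst's start-up and its own use of substrate. In this reckoning the turns do not depend on the free catalyst charge, so the target follows that charge and the weighing of free catalyst needs care. I reckoned nothing for the warmer flasks.

The forecast put Monday's first, with 33.3 % there, 22.6 % in Saturday's, 29.2 % in Tuesday's and 20 % in Sunday's, of which it said “The reaction is time-limited”. That Sunday's figure is lower than my 24.0 %.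

The simulation also put Monday's first, with 33.7 %, then 22.7 % in Saturday's, 29.6 % in Tuesday's and 19.9 % in Sunday's, where 18.0 % of the substrate still stood at the end. In Sunday's flask, self-condensation reached the midpoint of its turnover by 3.42 h. The passing of substrate and catalyst intermediate A into catalyst intermediate B reached its midpoint later, by 8.09 h. Sunday's target came to 4.15 turns per catalyst against my 5.01. In the neighbour charged with 0.019 M of free catalyst, 5.01 turns give 9.51 % target, and the computed flask held 8.44 %, which is 4.44 turns.

(All constants are assumed; no experiment stands behind them.)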